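The terminal ring, C1(Me2)–C2H2–C3H=C4H–C5(=CH2)–C6H, is a 3-methylenecyclohexene whose diene (exocyclic C5=CH2, ring C3=C4) beside gem-dimethyl C1 is the retron of a vinylallene Diels–Alder reaction. One cycloaddition of penta-1,2,4-triene to a 3-methylbut-2-enoyl imide of (R)-4-benzyloxazolidin-2-one forms C1–C2 and C5–C6, closes this ring (the only ring built, and so the last closed; the arene is bought) and sets C6. The adduct is reduced to the C10 alcohol, converted into a tetrazolyl sulfone and joined at C7=C8 by Julia–Kocienski olefination to an aryl C30 polyenal from crocetindial.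

Key step: step 3

Assumption: crocetindial and 2,3,4-trimethylbenzaldehyde are treated as purchasable speciality building blocks; atoms are numbered as in the first paragraph, C7 being the first chain carbon on C6.

Step 1
Reactants: 1 propargyl bromide (3-bromoprop-1-yne); 2 vinylmagnesium bromide
Product: 3 penta-1,2,4-triene (vinylallene)
Conditions: CuBr·SMe2 (5 mol%), THF, −40 → 0 °C; water wash into toluene, fractional distillation
Reagents that add atoms: none
Why: Copper-catalysed SN2′ coupling of a Grignard reagent with a propargylic bromide (the standard preparation of terminal allenes such as phenylallene) should place the vinyl group on the alkyne terminus and give the volatile vinylallene, no stereocentre being formed.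

Step 2
Reactants: 4 (R)-4-benzyloxazolidin-2-one; 5 3-methylbut-2-enoyl chloride
Product: 7 (R)-4-benzyl-3-(3-methylbut-2-enoyl)oxazolidin-2-one, via lithium (R)-4-benzyl-2-oxooxazolidin-3-ide 6 (not isolated)
Conditions: n-BuLi, THF, −78 °C; then 5, −78 → 0 °C
Reagents that add atoms: none
Why: N-Acylation of the pre-lithiated oxazolidinone with the acid chloride (standard imide formation) needs no amine base, so the 3-methylbut-2-enoyl group should not deconjugate through a vinylketene, and the stereocentre of 4 is untouched.

Step 3
Reactants: 3 penta-1,2,4-triene; 7 (R)-4-benzyl-3-(3-methylbut-2-enoyl)oxazolidin-2-one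
Product: 8 (R)-4-benzyl-3-[(S)-6,6-dimethyl-2-methylidenecyclohex-3-ene-1-carbonyl]oxazolidin-2-one
Conditions: Me2AlCl (1.5 equiv), 3 (3 equiv), CH2Cl2, −78 → −20 °C; cold 1 M HCl quench
Reagents that add atoms: none
Why: Me2AlCl binds both imide carbonyls, giving a cationic chelate that holds the enoyl group s-cis and activates the β,β-dimethyl dienophile; the conjugated C=C–C=C unit of 3 (allene central carbon to vinyl CH2) then adds in a concerted, asynchronous [4+2] cycloaddition. The reaction type is the Lewis-acid-promoted Diels–Alder reaction of an N-enoyl oxazolidinone (Evans auxiliary) with a vinylallene as the diene, and the closest precedent for the substitution pattern is the AlCl3-promoted addition of piperylene to mesityl oxide. The six-membered ring is closed by intermolecular [4+2] cycloaddition, both ring bonds (C1–C2 from the CMe2 carbon to the vinyl CH2, and C5–C6 from the α-carbon to the allene central carbon) forming in one step, while the untouched allene π bond becomes the exocyclic C5=CH2 and the new ring alkene is C3=C4. C6, the only new stereocentre, is controlled by the benzyl group of the (R)-auxiliary, which shields one face of the chelated s-cis dienophile so that the diene should add to the opposite face and give the (S) configuration; because C1 carries two methyl groups and neither diene terminus becomes stereogenic, no endo/exo question arises. The step needs "ortho" regioselectivity, which the hyperconjugating allene CH2 at the diene terminus should secure by placing the larger HOMO coefficient on the vinyl CH2 that attacks the electrophilic β-carbon, and it needs the conjugated diene to react in preference to the isolated allene π bond, which the [4+2] pathway favours. The product diene is locked s-trans and cannot add a second dienophile.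

Step 4
Reactants: 8 (R)-4-benzyl-3-[(S)-6,6-dimethyl-2-methylidenecyclohex-3-ene-1-carbonyl]oxazolidin-2-one
Product: 9 [(1S)-6,6-dimethyl-2-methylidenecyclohex-3-en-1-yl]methanol
Conditions: LiBH4, MeOH (1 equiv), Et2O, 0 °C
Reagents that add atoms: none
Why: Reductive cleavage of an N-acyloxazolidinone with LiBH4/MeOH should deliver hydride to the exocyclic carbonyl and release the primary alcohol and the auxiliary under non-basic conditions that neither epimerise C6 nor move the exocyclic double bond.

Step 5
Reactants: 9 [(1S)-6,6-dimethyl-2-methylidenecyclohex-3-en-1-yl]methanol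
Product: 10 5-({[(1S)-6,6-dimethyl-2-methylidenecyclohex-3-en-1-yl]methyl}sulfanyl)-1-phenyl-1H-tetrazole
Conditions: 1-phenyl-1H-tetrazole-5-thiol, PPh3, DIAD, THF, 0 °C → rt
Reagents that add atoms: 1-phenyl-1H-tetrazole-5-thiol, Sc1nnnn1-c1ccccc1
Why: Mitsunobu thioetherification, in which the acidic tetrazolethiol displaces the activated primary C7 hydroxyl by SN2, so that C6 is not involved.

Step 6
Reactants: 10 5-({[(1S)-6,6-dimethyl-2-methylidenecyclohex-3-en-1-yl]methyl}sulfanyl)-1-phenyl-1H-tetrazole
Product: 11 5-({[(1S)-6,6-dimethyl-2-methylidenecyclohex-3-en-1-yl]methyl}sulfonyl)-1-phenyl-1H-tetrazole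
Conditions: (NH4)6Mo7O24·4H2O (10 mol%), 30% aq. H2O2, EtOH, 0 °C → rt
Reagents that add atoms: hydrogen peroxide, OO
Why: Molybdate-catalysed peroxide oxidation of a sulfide to the sulfone is selective for sulfur and should leave the unactivated diene intact.

Step 7
Reactants: 12 2,3,4-trimethylbenzaldehyde
Product: 13 (2,3,4-trimethylphenyl)methanol
Conditions: NaBH4, MeOH, 0 °C
Reagents that add atoms: none
Why: Hydride reduction of an aromatic aldehyde with NaBH4 is straightforward and touches nothing else.

Step 8
Reactants: 13 (2,3,4-trimethylphenyl)methanol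
Product: 14 diethyl [(2,3,4-trimethylphenyl)methyl]phosphonate
Conditions: P(OEt)3 (3 equiv), ZnI2 (1.5 equiv), toluene, reflux
Reagents that add atoms: triethyl phosphite, CCOP(OCC)OCC
Why: ZnI2-mediated direct phosphonylation of a benzylic alcohol (a Michaelis–Arbuzov reaction through the benzylic iodide formed in the flask) suits this electron-rich benzyl alcohol and saves a separate halogenation.

Step 9
Reactants: 14 diethyl [(2,3,4-trimethylphenyl)methyl]phosphonate; 15 crocetindial
Product: 17 (2E,4E,6E,8E,10E,12E,14E,16E)-2,6,11,15-tetramethyl-17-(2,3,4-trimethylphenyl)heptadeca-2,4,6,8,10,12,14,16-octaenal, via potassium phosphonate carbanion 16 (not isolated)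
Conditions: KOtBu, THF, 0 °C; then added slowly to 15 (3 equiv), THF, 0 °C → rt
Reagents that add atoms: none
Why: Horner–Wadsworth–Emmons reaction of a benzylic phosphonate anion with an enal should give the aryl–CH=CH double bond as the E isomer, and inverse addition to an excess of the symmetrical dialdehyde should favour mono-olefination with recovery of unreacted 15.

Step 10
Reactants: 11 5-({[(1S)-6,6-dimethyl-2-methylidenecyclohex-3-en-1-yl]methyl}sulfonyl)-1-phenyl-1H-tetrazole; 17 the aryl C30 octaenal
Product: 19 (6S)-3,4-didehydro-γ,χ-carotene (the target), via potassium sulfonyl carbanion 18 (not isolated)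
Conditions: KN(SiMe3)2, THF, −78 °C; then 17, −78 °C → rt, under argon in the dark
Reagents that add atoms: none
Why: Julia–Kocienski olefination, in which the C7 sulfonyl carbanion adds to the aldehyde and Smiles rearrangement with loss of SO2 and the tetrazololate should give the C7=C8 double bond mainly as the E isomer; the base acts only at C7 and the product has no carbonyl group, so the C6 stereocentre is kept.

Compound list
1 | propargyl bromide (3-bromoprop-1-yne) | C#CCBr | starting material
2 | vinylmagnesium bromide | C=C[Mg]Br | starting material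
3 | penta-1,2,4-triene (vinylallene) | C=C=CC=C | intermediate
4 | (R)-4-benzyloxazolidin-2-one | O=C1N[C@H](Cc2ccccc2)CO1 | starting material
5 | 3-methylbut-2-enoyl chloride | CC(C)=CC(=O)Cl | starting material
6 | lithium (R)-4-benzyl-2-oxooxazolidin-3-ide | [Li+].O=C1[N-][C@H](Cc2ccccc2)CO1 | intermediate
7 | (R)-4-benzyl-3-(3-methylbut-2-enoyl)oxazolidin-2-one | CC(C)=CC(=O)N1[C@H](Cc2ccccc2)COC1=O | intermediate
8 | (R)-4-benzyl-3-[(S)-6,6-dimethyl-2-methylidenecyclohex-3-ene-1-carbonyl]oxazolidin-2-one | C=C1C=CCC(C)(C)[C@@H]1C(=O)N1[C@H](Cc2ccccc2)COC1=O | intermediate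
9 | [(1S)-6,6-dimethyl-2-methylidenecyclohex-3-en-1-yl]methanol | C=C1C=CCC(C)(C)[C@@H]1CO | intermediate
10 | 5-({[(1S)-6,6-dimethyl-2-methylidenecyclohex-3-en-1-yl]methyl}sulfanyl)-1-phenyl-1H-tetrazole | C=C1C=CCC(C)(C)[C@@H]1CSc1nnnn1-c1ccccc1 | intermediate
11 | 5-({[(1S)-6,6-dimethyl-2-methylidenecyclohex-3-en-1-yl]methyl}sulfonyl)-1-phenyl-1H-tetrazole | C=C1C=CCC(C)(C)[C@@H]1CS(=O)(=O)c1nnnn1-c1ccccc1 | intermediate
12 | 2,3,4-trimethylbenzaldehyde | O=Cc1ccc(C)c(C)c1C | starting material
13 | (2,3,4-trimethylphenyl)methanol | OCc1ccc(C)c(C)c1C | intermediate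
14 | diethyl [(2,3,4-trimethylphenyl)methyl]phosphonate | CCOP(=O)(OCC)Cc1ccc(C)c(C)c1C | intermediate
15 | crocetindial, (2E,4E,6E,8E,10E,12E,14E)-2,6,11,15-tetramethylhexadeca-2,4,6,8,10,12,14-heptaenedial | O=C/C(C)=C/C=C/C(C)=C/C=C/C=C(C)/C=C/C=C(C)/C=O | starting material
16 | potassium salt of the benzylic carbanion of 14 | [K+].CCOP(=O)(OCC)[CH-]c1ccc(C)c(C)c1C | intermediate
17 | (2E,4E,6E,8E,10E,12E,14E,16E)-2,6,11,15-tetramethyl-17-(2,3,4-trimethylphenyl)heptadeca-2,4,6,8,10,12,14,16-octaenal | O=C/C(C)=C/C=C/C(C)=C/C=C/C=C(C)/C=C/C=C(C)/C=C/c1ccc(C)c(C)c1C | intermediate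
18 | potassium salt of the C7 carbanion of 11 | [K+].C=C1C=CCC(C)(C)[C@@H]1[CH-]S(=O)(=O)c1nnnn1-c1ccccc1 | intermediate
19 | (6S)-3,4-didehydro-γ,χ-carotene, 1-{(1E,3E,5E,7E,9E,11E,13E,15E,17E)-18-[(1S)-6,6-dimethyl-2-methylidenecyclohex-3-en-1-yl]-3,7,12,16-tetramethyloctadeca-1,3,5,7,9,11,13,15,17-nonaen-1-yl}-2,3,4-trimethylbenzene | C=C1C=CCC(C)(C)[C@@H]1/C=C/C(C)=C/C=C/C(C)=C/C=C/C=C(C)/C=C/C=C(C)/C=C/c1ccc(C)c(C)c1C | target

Total step count: 10. Longest linear sequence: 6 steps (step 1 or 2, then steps 3, 4, 5, 6 and 10).

Steps most likely to fail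

1. Step 3. The dienophile carries two β-methyl groups, so the cycloaddition may be slower than Lewis-acid-induced oligomerisation of the triene, and the higher temperature then needed may erode facial selectivity. The fallback replaces auxiliary control by a racemic cycloaddition and a resolution. It sets out from 3, which is combined with commercial 3-methylbut-2-enal under AlCl3 (0.3 equiv, CH2Cl2, −40 → 0 °C, the conditions type under which piperylene adds to mesityl oxide). This should give rac-6,6-dimethyl-2-methylidenecyclohex-3-ene-1-carbaldehyde F1, which is not isolated, because the β,γ-unsaturated aldehyde would conjugate easily, but is reduced in the same flask (NaBH4, MeOH, −40 °C) to rac-(6,6-dimethyl-2-methylidenecyclohex-3-en-1-yl)methanol F2. Preparative chromatography on a chiral stationary phase should then separate the enantiomers; the (S)-enantiomer is 9, where the route is rejoined.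

2. Step 10. The conjugated aldehyde may give incomplete E selectivity in the addition and Smiles sequence, and vinylogous deprotonation of the polyenal by the sulfonyl carbanion may compete with addition. The fallback replaces the stereoselective sulfone olefination by a Wittig reaction followed by stereomutation. It sets out from 9: Appel iodination (I2, PPh3, imidazole, CH2Cl2, 0 °C) should give (4S)-4-(iodomethyl)-5,5-dimethyl-3-methylidenecyclohex-1-ene F3. Quaternisation (PPh3, MeCN, reflux) should give {[(1S)-6,6-dimethyl-2-methylidenecyclohex-3-en-1-yl]methyl}triphenylphosphonium iodide F4. Wittig reaction of F4 with 17 (NaN(SiMe3)2, THF, −78 °C → rt) should give mainly the (7Z)-isomer of the target F5. Iodine-catalysed photoisomerisation (I2 cat., hexane, daylight) should then equilibrate F5 to the all-E compound 19, where the route ends.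

3. Step 4. The acyl carbonyl is shielded by the quaternary C1 and by C5, so hydride may instead open the oxazolidinone ring at its own carbonyl. The fallback separates cleavage from reduction. It sets out from 8: LiOH and H2O2 (THF/H2O, 0 °C), in which the small hydroperoxide anion attacks the exocyclic carbonyl, should give (1S)-6,6-dimethyl-2-methylidenecyclohex-3-ene-1-carboxylic acid F6 and the recovered auxiliary. LiAlH4 (Et2O, 0 °C) should then reduce F6 to 9, where the route is rejoined.

Further compounds
F1 | step 3 | rac-6,6-dimethyl-2-methylidenecyclohex-3-ene-1-carbaldehyde | C=C1C=CCC(C)(C)C1C=O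
F2 | step 3 | rac-(6,6-dimethyl-2-methylidenecyclohex-3-en-1-yl)methanol | C=C1C=CCC(C)(C)C1CO
F3 | step 10 | (4S)-4-(iodomethyl)-5,5-dimethyl-3-methylidenecyclohex-1-ene | C=C1C=CCC(C)(C)[C@@H]1CI
F4 | step 10 | {[(1S)-6,6-dimethyl-2-methylidenecyclohex-3-en-1-yl]methyl}triphenylphosphonium iodide | C=C1C=CCC(C)(C)[C@@H]1C[P+](c1ccccc1)(c1ccccc1)c1ccccc1.[I-]
F5 | step 10 | (7Z)-isomer of 19 | C=C1C=CCC(C)(C)[C@@H]1\C=C/C(C)=C/C=C/C(C)=C/C=C/C=C(C)/C=C/C=C(C)/C=C/c1ccc(C)c(C)c1C
F6 | step 4 | (1S)-6,6-dimethyl-2-methylidenecyclohex-3-ene-1-carboxylic acid | C=C1C=CCC(C)(C)[C@@H]1C(=O)O
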